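**Assumptions**
- I take the SMILES as the normal-series drimane: 5α-H, 10β-Me, 9α-H with C11 equatorial, and C4 carrying an axial β-Me and an equatorial α-CH₂OH.
- The epoxyquinol ring configuration is taken as written, (1′S,2′S,6′R): the epoxide O is trans to the C6′-OH, which is cis-disposed to the drimane CH₂ on the opposite face. The catalyst pseudo-enantiomer in Step 20 is chosen to give that face.
- NBS bromination in Step 13 is assumed to favour C4 (ortho to OH, para to CHO, less hindered than C6). Any minor isomer is removed by chromatography.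

## Retrosynthetic overview
1. The target comes from late desilylation and ketal hydrolysis of an epoxy allylic alcohol. Its C6′-OH is set by chelation-controlled hydride reduction of an epoxy-dienone. The epoxide is made by a regio- and catalyst-controlled Weitz–Scheffer epoxidation of a quinone monoketal (the proposed new step).
2. The monoketal comes from PIDA/MeOH dearomatization of a p-methoxyphenol. The Ar–CH₂–C9 bond is made by Ni-catalysed cross-electrophile coupling of an aryl bromide and a drimenyl iodide.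
3. The drimane comes from (E,E)-farnesol: terminal E-methyl SeO₂ oxidation, Sharpless AE of the new allylic alcohol, then a Ti(III) epoxy-polyene cascade. The cascade closes ring A, then ring B, and sets C3, C4, C5, C9 and C10; the C3-OH is later removed.
4. The exocyclic C8=C12 alkene is converted to the Δ7-8-methyl alkene through the 8-ketone, enol triflate and methylation.

## Route

**Step 1**
Reactants: 1 (2E,6E)-farnesol
Product: 2 farnesyl TBS ether
Conditions: TBSCl, imidazole, DMF, rt
Reagents that add atoms: TBSCl, CC(C)(C)[Si](C)(C)Cl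
Why: Silyl protection of the primary alcohol.

**Step 2**
Reactants: 2
Product: 3 (2E,6E,10E)-12-hydroxyfarnesyl TBS ether
Conditions: SeO₂ (5 mol %), TBHP, CH₂Cl₂, 0 °C→rt; then NaBH₄, MeOH, 0 °C
Reagents that add atoms: TBHP, CC(C)(C)OO (source of the new OH oxygen); SeO₂, O=[Se]=O
Why: Umbreit–Sharpless allylic oxidation hits the most electron-rich, accessible terminal alkene at its E-methyl (trans to the chain). The NaBH₄ reduces over-oxidised aldehyde to the alcohol.

**Step 3**
Reactants: 3
Product: 4 epoxy alcohol, (10S,11S)-10,11-epoxy-12-hydroxyfarnesyl TBS ether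
Conditions: Ti(OiPr)₄, L-(+)-DET, TBHP, 3 Å MS, CH₂Cl₂, −20 °C
Reagents that add atoms: TBHP, CC(C)(C)OO (epoxide O)
Why: Sharpless asymmetric epoxidation is chemoselective for the allylic-alcohol alkene, and L-(+)-DET gives the (10S) epoxide. This becomes the C3 (3S, 3β-OH) centre that the cascade relays to the whole decalin.

**Step 4**
Reactants: 4
Product: 5 C12-TBDPS ether of 4
Conditions: TBDPSCl, imidazole, DMAP, DMF, rt
Reagents that add atoms: TBDPSCl, CC(C)(C)[Si](c1ccccc1)(c1ccccc1)Cl
Why: Silyl protection with a group that can later be told apart from the C11 TBS ether.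

**Step 5**
Reactants: 5
Product: 6 3β-hydroxy-4α-(TBDPSOCH₂)-4β-methyl-drim-8(12)-en-11-yl TBS ether
Conditions: Cp₂TiCl₂ (cat.), Mn, 2,4,6-collidine, TMSCl, THF, rt; aqueous work-up
Reagents that add atoms: none (the TMS ether formed is cleaved on work-up)
Why: Ti(III) epoxide homolysis gives a tertiary C4 radical that cascades 6-endo onto C5=C10 and then C9=C8 through a chair–chair array, giving the trans-decalin (5α-H, 10β-Me, 9α-H, C11 equatorial). The bulky CH₂OTBDPS sits equatorial (4α) and the Me axial (4β). This is a Cuerva–Oltra-type radical epoxypolyene cyclisation, and Ti(III) β-H elimination gives the exocyclic alkene.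

**Step 6**
Reactants: 6
Product: 7 O-phenyl thionocarbonate of 6
Conditions: PhOC(S)Cl, pyridine, DMAP, CH₂Cl₂, rt
Reagents that add atoms: phenyl chlorothionoformate, S=C(Cl)Oc1ccccc1
Why: Activates the hindered 3β-OH for Barton–McCombie deoxygenation.

**Step 7**
Reactants: 7
Product: 8 3-deoxy compound
Conditions: Bu₃SnH, AIBN, PhMe, 110 °C
Reagents that add atoms: none (H only)
Why: Barton–McCombie radical deoxygenation; C3 becomes CH₂ and the ring stereocentres are not involved.

**Step 8**
Reactants: 8
Product: 9 8-oxo-drimane bis-silyl ether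
Conditions: O₃, CH₂Cl₂, −78 °C; then PPh₃
Reagents that add atoms: ozone, [O-][O+]=O (ketone O)
Why: Ozonolysis of the 1,1-disubstituted alkene; the C9 α-stereocentre is the thermodynamic equatorial-C11 isomer.

**Step 9**
Reactants: 9
Product: 10 Δ7-8-enol triflate
Conditions: KHMDS, THF, −78 °C; then PhNTf₂, −78→0 °C
Reagents that add atoms: PhNTf₂, O=S(=O)(C(F)(F)F)N(c1ccccc1)S(=O)(=O)C(F)(F)F (supplies Tf)
Why: Kinetic deprotonation occurs at the C7 methylene rather than the C9 methine, so the Δ7 triflate forms regioselectively. The C11-OTBS is a poor leaving group, so β-elimination is avoided.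

**Step 10**
Reactants: 10
Product: 11 Δ7-8-methyl drimene bis-silyl ether
Conditions: Pd(PPh₃)₄ (5 mol %), AlMe₃, THF, 60 °C
Reagents that add atoms: AlMe₃, C[Al](C)C (supplies CH₃)
Why: Pd-catalysed Negishi-type methylation of the alkenyl triflate gives the C8-methyl Δ7 alkene with no stereocentre affected.

**Step 11**
Reactants: 11
Product: 12 C11 primary alcohol (C18-OTBDPS retained)
Conditions: HF·pyridine, pyridine, THF, 0 °C→rt
Reagents that add atoms: none
Why: The primary TBS ether is cleaved selectively in the presence of TBDPS.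

**Step 12**
Reactants: 12
Product: 13 drimenyl iodide
Conditions: I₂, PPh₃, imidazole, CH₂Cl₂, 0 °C→rt
Reagents that add atoms: I₂, II (supplies I)
Why: Appel-type SN2 iodination at a non-stereogenic primary carbon.

**Step 13**
Reactants: 14 5-hydroxy-2-methoxybenzaldehyde
Product: 15 4-bromo-5-hydroxy-2-methoxybenzaldehyde
Conditions: NBS, CH₂Cl₂, 0 °C
Reagents that add atoms: NBS, O=C1CCC(=O)N1Br
Why: Electrophilic bromination ortho to the phenol OH at the less hindered C4.

**Step 14**
Reactants: 15
Product: 16 aryl pivalate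
Conditions: PivCl, Et₃N, DMAP, CH₂Cl₂, 0 °C
Reagents that add atoms: pivaloyl chloride, CC(C)(C)C(=O)Cl
Why: Acylation gives a phenol protecting group that survives the Ni coupling.

**Step 15**
Reactants: 16
Product: 17 benzylic alcohol
Conditions: NaBH₄, EtOH/THF, 0 °C
Reagents that add atoms: none (H only)
Why: Chemoselective aldehyde reduction; the hindered aryl pivalate survives at 0 °C.

**Step 16**
Reactants: 17
Product: 18 aryl bromide, benzylic TBS ether
Conditions: TBSCl, imidazole, DMF, rt
Reagents that add atoms: TBSCl, CC(C)(C)[Si](C)(C)Cl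
Why: Silyl protection of the benzylic alcohol.

**Step 17**
Reactants: 13 drimenyl iodide; 18 aryl bromide
Product: 19 Ar–CH₂–drimane
Conditions: NiI₂·xH₂O (10 mol %), 4,4′-dimethoxy-2,2′-bipyridine (10 mol %), Mn, NaI, DMA, 60 °C
Reagents that add atoms: none (the two fragments join)
Why: Weix-type Ni-catalysed cross-electrophile coupling selectively joins an aryl bromide to a primary alkyl iodide.

**Step 18**
Reactants: 19
Product: 20 free phenol
Conditions: DIBAL-H, CH₂Cl₂, −78→0 °C
Reagents that add atoms: none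
Why: Reductive cleavage of the aryl pivalate while silyl ethers and the Δ7 alkene survive.

**Step 19**
Reactants: 20
Product: 21 quinone monoketal, a 4,4-dimethoxycyclohexa-2,5-dienone with the C6′ ketone next to C1′-alkyl
Conditions: PhI(OAc)₂, MeOH, 0 °C
Reagents that add atoms: methanol, CO (supplies the second OMe)
Why: Oxidative dearomatization of a p-methoxyphenol places the ketal on the OMe-bearing carbon (C3′) and the ketone on the phenol carbon (C6′).

**Step 20**
Reactants: 21
Product: 22 epoxy-dienone ketal (C1′–C2′ epoxide, C6′ ketone)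
Conditions: aq. NaOCl, N-(9-anthracenylmethyl)cinchonidinium or -cinchoninium bromide (10 mol % of the pseudo-enantiomer that leads to 22), PhMe, 0 °C
Reagents that add atoms: NaOCl, [O-]Cl.[Na+] (epoxide O)
Why: Proposed new method: catalyst-controlled, regio- and enantiofacial Weitz–Scheffer epoxidation of a 2-alkyl quinone monoketal. Only the C1′=C2′ enone has an unhindered β-CH (C2′), because the other β-carbon, C4′, carries CH₂OTBS and sits next to the quaternary ketal. The ion-paired OCl⁻/OOH⁻ adds there and closes the enolate onto O–X, so C1′ becomes the quaternary epoxide carbon. The chiral ammonium pair overrides the remote drimane bias, which is why a catalyst is needed. Closest known reaction types are cinchona phase-transfer epoxidation of enones and of 2-methylnaphthoquinone; the pseudo-enantiomer picks the face.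

**Step 21**
Reactants: 22
Product: 23 epoxy allylic alcohol (C6′-OH trans to the epoxide O)
Conditions: Zn(BH₄)₂, Et₂O, −20 °C
Reagents that add atoms: none (H only)
Why: Zn²⁺ chelates the C6′ carbonyl and the adjacent epoxide O and delivers hydride from the epoxide face, while the large C11 substituent on C1′ blocks the opposite face. This is a chelation-controlled 1,2-reduction and gives the required 6′R alcohol.

**Step 22**
Reactants: 23
Product: 24 epoxy enone, TBS/TBDPS-protected
Conditions: PPTS (20 mol %), acetone/H₂O 10:1, 40 °C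
Reagents that add atoms: water, O
Why: Mild acid hydrolysis of the allylic (vinylogous) dimethyl ketal reveals the C3′ enone without touching the stereocentres.

**Step 23**
Reactants: 24
Product: 25 Epoxypholamin A
Conditions: TBAF, AcOH, THF, 0 °C→rt
Reagents that add atoms: none
Why: Buffered fluoride removes both the TBS and TBDPS ethers and leaves the epoxy-enone intact.

## Compound list
1 | (2E,6E)-farnesol | OC/C=C(\C)CC/C=C(\C)CCC=C(C)C | starting material
2 | farnesyl TBS ether | CC(C)(C)[Si](C)(C)OC/C=C(\C)CC/C=C(\C)CCC=C(C)C | intermediate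
3 | 12-hydroxyfarnesyl TBS ether | CC(C)(C)[Si](C)(C)OC/C=C(\C)CC/C=C(\C)CC/C=C(\C)CO | intermediate
4 | (10S,11S)-epoxy alcohol | CC(C)(C)[Si](C)(C)OC/C=C(\C)CC/C=C(\C)CC[C@@H]1O[C@@]1(C)CO | intermediate
5 | epoxy TBDPS ether | CC(C)(C)[Si](C)(C)OC/C=C(\C)CC/C=C(\C)CC[C@@H]1O[C@@]1(C)CO[Si](c2ccccc2)(c2ccccc2)C(C)(C)C | intermediate
6 | 3β-hydroxy bicyclic exocyclic alkene | C=C1CC[C@H]2[C@](C)(CO[Si](c3ccccc3)(c3ccccc3)C(C)(C)C)[C@@H](O)CC[C@]2(C)[C@H]1CO[Si](C)(C)C(C)(C)C | intermediate
7 | O-phenyl thionocarbonate | C=C1CC[C@H]2[C@](C)(CO[Si](c3ccccc3)(c3ccccc3)C(C)(C)C)[C@@H](OC(=S)Oc3ccccc3)CC[C@]2(C)[C@H]1CO[Si](C)(C)C(C)(C)C | intermediate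
8 | 3-deoxy bicycle | C=C1CC[C@H]2[C@](C)(CO[Si](c3ccccc3)(c3ccccc3)C(C)(C)C)CCC[C@]2(C)[C@H]1CO[Si](C)(C)C(C)(C)C | intermediate
9 | 8-ketone | O=C1CC[C@H]2[C@](C)(CO[Si](c3ccccc3)(c3ccccc3)C(C)(C)C)CCC[C@]2(C)[C@H]1CO[Si](C)(C)C(C)(C)C | intermediate
10 | enol triflate | FC(F)(F)S(=O)(=O)OC1=CC[C@H]2[C@](C)(CO[Si](c3ccccc3)(c3ccccc3)C(C)(C)C)CCC[C@]2(C)[C@H]1CO[Si](C)(C)C(C)(C)C | intermediate
11 | Δ7-drimene bis-silyl ether | CC1=CC[C@H]2[C@](C)(CO[Si](c3ccccc3)(c3ccccc3)C(C)(C)C)CCC[C@]2(C)[C@H]1CO[Si](C)(C)C(C)(C)C | intermediate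
12 | C11 alcohol | CC1=CC[C@H]2[C@](C)(CO[Si](c3ccccc3)(c3ccccc3)C(C)(C)C)CCC[C@]2(C)[C@H]1CO | intermediate
13 | drimenyl iodide | CC1=CC[C@H]2[C@](C)(CO[Si](c3ccccc3)(c3ccccc3)C(C)(C)C)CCC[C@]2(C)[C@H]1CI | intermediate
14 | 5-hydroxy-2-methoxybenzaldehyde | COc1ccc(O)cc1C=O | starting material
15 | 4-bromo-5-hydroxy-2-methoxybenzaldehyde | COc1cc(Br)c(O)cc1C=O | intermediate
16 | aryl pivalate | COc1cc(Br)c(OC(=O)C(C)(C)C)cc1C=O | intermediate
17 | benzylic alcohol | COc1cc(Br)c(OC(=O)C(C)(C)C)cc1CO | intermediate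
18 | aryl bromide TBS ether | COc1cc(Br)c(OC(=O)C(C)(C)C)cc1CO[Si](C)(C)C(C)(C)C | intermediate
19 | coupled arene | CC1=CC[C@H]2[C@](C)(CO[Si](c3ccccc3)(c3ccccc3)C(C)(C)C)CCC[C@]2(C)[C@H]1Cc5cc(OC)c(CO[Si](C)(C)C(C)(C)C)cc5OC(=O)C(C)(C)C | intermediate
20 | phenol | CC1=CC[C@H]2[C@](C)(CO[Si](c3ccccc3)(c3ccccc3)C(C)(C)C)CCC[C@]2(C)[C@H]1Cc5cc(OC)c(CO[Si](C)(C)C(C)(C)C)cc5O | intermediate
21 | quinone monoketal | CC1=CC[C@H]2[C@](C)(CO[Si](c3ccccc3)(c3ccccc3)C(C)(C)C)CCC[C@]2(C)[C@H]1CC5=CC(OC)(OC)C(CO[Si](C)(C)C(C)(C)C)=CC5=O | intermediate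
22 | epoxy-dienone ketal | CC1=CC[C@H]2[C@](C)(CO[Si](c3ccccc3)(c3ccccc3)C(C)(C)C)CCC[C@]2(C)[C@H]1C[C@@]56O[C@@H]5C(OC)(OC)C(CO[Si](C)(C)C(C)(C)C)=CC6=O | intermediate
23 | epoxy allylic alcohol ketal | CC1=CC[C@H]2[C@](C)(CO[Si](c3ccccc3)(c3ccccc3)C(C)(C)C)CCC[C@]2(C)[C@H]1C[C@@]56O[C@@H]5C(OC)(OC)C(CO[Si](C)(C)C(C)(C)C)=C[C@H]6O | intermediate
24 | epoxy enone, silyl-protected | CC1=CC[C@H]2[C@](C)(CO[Si](c3ccccc3)(c3ccccc3)C(C)(C)C)CCC[C@]2(C)[C@H]1C[C@@]56O[C@@H]5C(=O)C(CO[Si](C)(C)C(C)(C)C)=C[C@H]6O | intermediate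
25 | Epoxypholamin A | CC1=CC[C@H]2[C@](C)(CO)CCC[C@]2(C)[C@H]1C[C@@]12O[C@@H]1C(=O)C(CO)=C[C@H]2O | target

**Total steps:** 23. **Longest linear sequence:** 19 (steps 1–12 and 17–23, from farnesol). The aryl branch is 4 steps (13–16).

**Three steps most likely to fail**
1. **Step 20 (the proposed new epoxidation).** Diastereoselectivity against the remote drimane stereocentres may be poor, or the ketal may not survive.
   - Fallback: a different approach using known chemistry. Reduce dienone 21 with a CBS catalyst to the dienol, do a VO(acac)₂/TBHP hydroxyl-directed epoxidation of the more electron-rich C1′=C2′ alkene, then oxidise with DMP back to 22 and continue with Step 21.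
2. **Step 5 (Ti(III) cascade with the oxygenated C12 terminus).** The yield may be low or the C4 selectivity poor.
   - Fallback: build the decalin from (S)-5,8a-dimethyl-Wieland–Miescher ketone by Stork reductive alkylation, adding the α-CH₂OR group to the C4 enolate from the α-face.
3. **Step 17 (Ni cross-electrophile coupling of the β-branched drimenyl iodide with the ortho-substituted aryl bromide).** Homocoupling or β-H elimination may dominate.
   - Fallback: a polar route. Oxidise alcohol 12 to the C11 aldehyde, add the aryllithium from a MOM-protected analogue of 18, then deoxygenate the benzylic alcohol (Barton–McCombie).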